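The earlier runs and the new flask come from a simulation from invented constants, and the scatter is random.

in all of them: Z 0.10 M
- green: E 0.076 M; run made earlier
- grey: E 0.16 M; run made earlier
- noon: E 0.110 M; time 8.0 h
- autumn: E 0.220 M; time 8.0 h

| run | time / h | Z / % | J / % |
|---|---|---|---|
| green | 1.00 | 47 | 34 |
| green | 2.00 | 38 | 35 |
| green | 3.00 | 32 | 37 |
| green | 4.00 | 29 | 37 |
| grey | 0.333 | 56 | 39 |
| grey | 0.667 | 38 | 52 |
| grey | 1.50 | 20 | 61 |
| grey | 4.00 | 11 | 70 |

(each reading ± 2 percentage points)

- a species is counted by the Z in it: one D counts as two
- reactions considered so far: Z + E -> X + J; E + X <-> G; 2 Z -> D; J -> Q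

- part of the Z that has reacted at the end, noon
- part of the Z that has reacted at the end, autumn
- what raising the concentration of E from its lowest to its highest value here does to the part of the Z that has reacted (changes below 5 percentage points count as none) (it rises / no change / it falls)

Charge each J two E: one makes it, and the X set free holds the second as G. You can read this price in green, where E is 76.0% of the Z and J levels off at a reading of 37%. Z still falls there, from 38% to 29%, so a Z molecule has a fork: it meets E, or it meets another Z and goes to D. Noon has 55.0% as its allowance, the E charge over twice the Z charge, which is the part of the Z that E carries to J at that price. Autumn has 110%. Between those two green readings, one over the remaining fraction of Z climbs by 0.408 /h, which I take as the pace of pairing.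

Now take noon to two extremes. If E acts first, 45.0% of the Z remains, pairing then leaves 18.2% at 8.0 h, and 81.8% has reacted. If pairing acts first, it leaves 23.4%, less than the allowance, so E then takes the remainder and no Z stays. The real flask runs both forks together, so I expect it between them. J read level in green by a quarter of this time; taking E in noon to be used up early as well, I put noon a little above the E-first figure. Autumn's allowance exceeds the charge, so both extremes empty that flask of Z.

The forecast says 86%, 99.7% and it rises, holding that “each J uses about two E”. The flask gives 86.3% for noon and 99.8% for autumn; from noon to autumn it rises, by 13 percentage points.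

    Z + E → X + J (k = 0.220 /M/min)
    E + X ⇌ G, settled at all times (K = 58000 /M)
    2 Z → D (k = 0.0370 /M/min)
    J → Q (k = 2.60 × 10⁻⁴ /min)

In noon E is the limiting reagent, down to 0.815% of its charge at 8.00 h, and J and Q together hold 55.1% against the allowance of 55.0%. Take autumn with Z cut to 0.025 M: the allowance is 440%, so if each Z became J, 77.3% of the E would remain. That flask ends with J 87.0%, Q 11.0%, D 2.02%, and E at 77.7% of its own charge.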